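The tetrahydropyran (O1, C2 aryl, C3 side chain, C4 phloroglucinol ring A, C5, C6 arylethyl) is disconnected across C4–C5 and O1–C6. Ring A makes C4 a stabilised benzylic cation, so an acyclic C2–C3–C4 array, set by one oxazolidinone auxiliary through cuprate addition and anti-aldol, is linked to raspberry ketone by a temporary O1–Si–O enol-silane tether. Ionisation at C4 lets the tethered enol carbon C5 alkylate C4 on the face next to C2; the liberated C6 ketone is captured by O1 with loss of silicon and reduced axially, so both bonds and both new stereocentres arise in one flask. Late ortho-lithiation and acylation install the chalcone.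

Key step: step 17

Remark: TBS = tert-butyldimethylsilyl, MOM = methoxymethyl; the ring-A benzylic carbon of 29, 30 and 33 is an epimer mixture of no consequence, because it is ionised in step 17.

Step 1
Reactants: 1 methyl 3-(4-hydroxyphenyl)propanoate
Product: 2 methyl 3-[4-(TBSO)phenyl]propanoate
Conditions: TBSCl, imidazole, DMF, rt
Reagents that add atoms: tert-butyldimethylsilyl chloride, CC(C)(C)[Si](C)(C)Cl
Why: Imidazole-promoted silylation of the phenol (silyl ether formation) leaves the ester untouched.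

Step 2
Reactants: 2 methyl 3-[4-(TBSO)phenyl]propanoate
Product: 3 3-[4-(TBSO)phenyl]propanal
Conditions: iBu2AlH (1.05 equiv), CH2Cl2, −78 °C; Rochelle salt work-up
Reagents that add atoms: none
Why: Partial ester reduction stops at the aldehyde because the tetrahedral aluminium hemiacetal is stable at −78 °C.

Step 3
Reactants: 3 3-[4-(TBSO)phenyl]propanal
Product: 4 (3S)-1-[4-(TBSO)phenyl]hex-5-yn-3-ol
Conditions: allenylboronic acid pinacol ester, (R)-3,3'-bis(2,4,6-triisopropylphenyl)-1,1'-binaphthyl-2,2'-diyl hydrogen phosphate (10 mol%), 4 Å MS, toluene, −20 °C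
Reagents that add atoms: allenylboronic acid pinacol ester, C=C=CB1OC(C)(C)C(C)(C)O1
Why: Brønsted-acid-catalysed asymmetric propargylboration through a closed six-membered transition state organised by the chiral phosphate, in which Re-face attack on the aldehyde should set the (S)-carbinol.

Step 4
Reactants: 4 (3S)-1-[4-(TBSO)phenyl]hex-5-yn-3-ol
Product: 5 (3S)-3-(TBSO)-1-[4-(TBSO)phenyl]hex-5-yne
Conditions: TBSOTf, 2,6-lutidine, CH2Cl2, 0 °C
Reagents that add atoms: tert-butyldimethylsilyl triflate, CC(C)(C)[Si](C)(C)OS(=O)(=O)C(F)(F)F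
Why: Silyl triflate silylation of the secondary alcohol is fast and does not touch the terminal alkyne.

Step 5
Reactants: 5 (3S)-3-(TBSO)-1-[4-(TBSO)phenyl]hex-5-yne
Product: 7 (1E,4S)-1-iodo-4-(TBSO)-6-[4-(TBSO)phenyl]hex-1-ene, via alkenylzirconocene chloride 6 (not isolated)
Conditions: Cp2Zr(H)Cl, THF, rt; then I2, 0 °C
Reagents that add atoms: iodine, II
Why: Hydrozirconation adds Zr–H syn and anti-Markovnikov to the terminal alkyne, and iodinolysis of the C–Zr bond with retention gives the (E)-vinyl iodide.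

Step 6
Reactants: 8 (E)-4-hydroxycinnamic acid
Product: 10 (E)-3-[4-(TBSO)phenyl]prop-2-enoic acid, via silyl ester 9 (not isolated)
Conditions: TBSCl (2.5 equiv), imidazole, DMF, rt; then AcOH, THF/H2O, rt
Reagents that add atoms: tert-butyldimethylsilyl chloride, CC(C)(C)[Si](C)(C)Cl
Why: Exhaustive silylation followed by selective hydrolysis of the much more labile silyl ester frees the acid while the aryl silyl ether survives.

Step 7
Reactants: 10 (E)-3-[4-(TBSO)phenyl]prop-2-enoic acid; 11 (S)-4-benzyl-oxazolidin-2-one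
Product: 13 (4S)-4-benzyl-3-[(E)-3-[4-(TBSO)phenyl]prop-2-enoyl]oxazolidin-2-one, via mixed pivalic anhydride 12 (not isolated)
Conditions: PivCl, Et3N, THF, −20 °C; then 11, LiCl, −20 °C → rt
Reagents that add atoms: none
Why: LiCl-assisted N-acylation of the oxazolidinone by the mixed anhydride occurs at the less hindered cinnamoyl carbonyl and keeps the (E)-alkene.

Step 8
Reactants: 10 (E)-3-[4-(TBSO)phenyl]prop-2-enoic acid
Product: 15 (E)-N-methoxy-N-methyl-3-[4-(TBSO)phenyl]prop-2-enamide, via acyl imidazolide 14 (not isolated)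
Conditions: 1,1'-carbonyldiimidazole (1.2 equiv), CH2Cl2, rt; then MeNH(OMe)·HCl, rt
Reagents that add atoms: N,O-dimethylhydroxylamine hydrochloride, CNOC.Cl
Why: Carbonyldiimidazole-mediated amide coupling, in which the acid is converted into the acyl imidazolide with loss of carbon dioxide and the liberated imidazole frees the amine from its hydrochloride for aminolysis, gives the Weinreb amide without touching the aryl silyl ether or the (E)-alkene.

Step 9
Reactants: 16 5-methoxybenzene-1,3-diol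
Product: 17 1-methoxy-3,5-bis(methoxymethoxy)benzene
Conditions: MOMCl, iPr2NEt, CH2Cl2, 0 °C → rt
Reagents that add atoms: chloromethyl methyl ether, COCCl
Why: O-alkylation of both phenols (Williamson-type acetal formation) installs the two groups that later direct the lithiations.

Step 10
Reactants: 18 4-(4-hydroxyphenyl)butan-2-one
Product: 19 4-[4-(TBSO)phenyl]butan-2-one
Conditions: TBSCl, imidazole, DMF, rt
Reagents that add atoms: tert-butyldimethylsilyl chloride, CC(C)(C)[Si](C)(C)Cl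
Why: Phenol silylation as in step 1, with the ketone inert.

Step 11
Reactants: 7 (1E,4S)-1-iodo-4-(TBSO)-6-[4-(TBSO)phenyl]hex-1-ene; 13 (4S)-4-benzyl-3-[(E)-3-[4-(TBSO)phenyl]prop-2-enoyl]oxazolidin-2-one
Product: 22 (4S)-4-benzyl-3-{(3R,4E,7S)-7-(TBSO)-3,9-bis[4-(TBSO)phenyl]non-4-enoyl}oxazolidin-2-one, via alkenyllithium 20 (not isolated), via alkenylmagnesium bromide 21 (not isolated)
Conditions: 7 (1.6 equiv), t-BuLi (3.2 equiv), Et2O, −78 °C; MgBr2·OEt2, −78 → 0 °C; CuBr·SMe2 (0.5 equiv), THF/Me2S, −40 °C; then 13, −40 → −10 °C; NH4Cl (aq)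
Reagents that add atoms: none
Why: Auxiliary-controlled copper-mediated conjugate addition in which the alkenyl reagent (formed with retention of the E geometry) attacks the Mg-chelated syn-s-cis enoyl imide on the face opposite the benzyl group of the auxiliary, which should set the benzylic centre as 3R.

Step 12
Reactants: 22 (4S)-4-benzyl-3-{(3R,4E,7S)-7-(TBSO)-3,9-bis[4-(TBSO)phenyl]non-4-enoyl}oxazolidin-2-one; 23 4-(TBSO)benzaldehyde
Product: 25 (4S)-4-benzyl-3-{(2R,3S,4E,7S)-7-(TBSO)-2-[(S)-hydroxy[4-(TBSO)phenyl]methyl]-3,9-bis[4-(TBSO)phenyl]non-4-enoyl}oxazolidin-2-one, via trimethylsilyl ether 24 (not isolated)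
Conditions: MgCl2 (20 mol%), Et3N, Me3SiCl, EtOAc, rt; then CF3CO2H (cat.), MeOH
Reagents that add atoms: none
Why: Magnesium-halide-catalysed direct anti-aldol reaction of the N-acyl oxazolidinone, in which the chelated (Z)-magnesium enolate should react with the aryl aldehyde on the face opposite the auxiliary benzyl group (boat transition state) to set C-2 (R) and the carbinol carbon (S) anti, with silylation of the aldolate turning the catalyst over.

Step 13
Reactants: 25 anti-aldol imide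
Product: 26 (1S,2S)-1-[4-(TBSO)phenyl]-2-{(1S,2E,5S)-5-(TBSO)-1,7-bis[4-(TBSO)phenyl]hept-2-en-1-yl}propane-1,3-diol
Conditions: LiBH4, MeOH (1 equiv), THF, 0 °C
Reagents that add atoms: none
Why: Hydroxyl-assisted reductive cleavage of the imide releases the primary alcohol and the recoverable auxiliary without epimerising the α-centre.

Step 14
Reactants: 26 1,3-diol
Product: 27 (2R,3S,4E,7S)-7-(TBSO)-2-[(S)-hydroxy[4-(TBSO)phenyl]methyl]-3,9-bis[4-(TBSO)phenyl]non-4-enal
Conditions: 2,2,6,6-tetramethylpiperidin-1-oxyl (20 mol%), PhI(OAc)2, CH2Cl2, rt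
Reagents that add atoms: none
Why: Nitroxyl-catalysed oxidation is selective for the primary over the hindered secondary benzylic alcohol and stops at the aldehyde under anhydrous, non-basic conditions that should not epimerise the α-centre.

Step 15
Reactants: 17 1-methoxy-3,5-bis(methoxymethoxy)benzene; 27 β-hydroxy aldehyde
Product: 30 (1S,2R)-3-methoxy-3-[4-methoxy-2,6-bis(methoxymethoxy)phenyl]-1-[4-(TBSO)phenyl]-2-{(1S,2E,5S)-5-(TBSO)-1,7-bis[4-(TBSO)phenyl]hept-2-en-1-yl}propan-1-ol (C-3 epimers), via aryllithium 28 (not isolated), via benzylic diol 29 (not isolated)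
Conditions: 17 (3 equiv), n-BuLi, THF, 0 °C; then 27, −78 °C; NH4Cl (aq); then pyridinium p-toluenesulfonate (cat.), MeOH, 0 °C → rt
Reagents that add atoms: methanol, CO
Why: Directed ortho-metalation between the two MOM ethers gives the aryllithium, its 1,2-addition to the aldehyde needs no facial control, and the SN1 methanolysis is selective for the far more ionisable trioxygenated benzylic alcohol, leaving the other carbinol free.

Step 16
Reactants: 19 4-[4-(TBSO)phenyl]butan-2-one; 30 benzylic methyl ether alcohol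
Product: 33 diisopropylsilylene-tethered enol silane of 30 and 19, via lithium enolate 31 (not isolated), via enoxychlorosilane 32 (not isolated)
Conditions: 19, lithium diisopropylamide, THF, −78 °C; iPr2SiCl2 (3 equiv), −78 °C → rt, volatiles removed in vacuo; then 30, imidazole, 4-(dimethylamino)pyridine (cat.), CH2Cl2, 0 °C → rt
Reagents that add atoms: dichlorodiisopropylsilane, CC(C)[Si](Cl)(Cl)C(C)C
Why: Kinetic deprotonation at the methyl group, O-silylation by excess dichlorosilane and silylation of the only free alcohol by the resulting chlorosilane assemble the unsymmetrical silaketal that serves as a temporary silicon tether.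

Step 17
Reactants: 33 diisopropylsilylene-tethered enol silane
Product: 36 (2S,3R,4R,6S)-4-[4-methoxy-2,6-bis(methoxymethoxy)phenyl]-2-[4-(TBSO)phenyl]-6-{2-[4-(TBSO)phenyl]ethyl}-3-{(1S,2E,5S)-5-(TBSO)-1,7-bis[4-(TBSO)phenyl]hept-2-en-1-yl}tetrahydro-2H-pyran, via silyl triflate ketone 34 (not isolated), via tetrahydropyranylium triflate 35 (not isolated)
Conditions: Me3SiOTf (1.2 equiv), 2,6-di-tert-butyl-4-methylpyridine, CH2Cl2 (0.005 M), −78 °C; then Et3SiH (5 equiv), −78 → −20 °C; NaHCO3 (aq)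
Reagents that add atoms: none
Why: Proposed new method: Me3SiOTf ionises the methoxy group at the benzylic carbon (future C4), whose cation is stabilised by the para-methoxy and both ortho-MOM-oxy groups of ring A, the silicon-tethered enol silane attacks it through C5 (8-membered, enol-endo closure), O1 then adds transannularly to the silyl-activated C6 carbonyl (6-exo-trig) with expulsion of the silicon, and Et3SiH reduces the resulting tetrahydropyranylium ion 35. The closest known reaction types are the Lewis-acid SN1 benzylation of silyl enol ethers and the reductive etherification of δ-silyloxy ketones, merged here intramolecularly through a temporary silicon tether. C4 is controlled by the tether together with A(1,3) strain: the C3–H bond eclipses the ortho-disubstituted aryl plane of the cation, which places C2 with its O1–Si–O arm on one face and the bulky C3 side chain on the other, so C5 is delivered syn to C2 and ring A ends up equatorial and trans to the C3 substituent. C6 is set by axial hydride delivery to the half-chair oxocarbenium ion, which puts the arylethyl group equatorial (2,6-cis). The step needs ionisation of the ring-A benzylic ether in preference to the p-silyloxybenzylic O1–C2 bond and capture of the cation faster than elimination or Friedel–Crafts closure onto neighbouring aryl rings; the much greater cation-stabilising power of ring A, the high nucleophilicity of the enol silane, high dilution and the delayed addition of the silane (which avoids benzylic deoxygenation) should secure this.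

Step 18
Reactants: 36 tetrahydropyran; 15 (E)-N-methoxy-N-methyl-3-[4-(TBSO)phenyl]prop-2-enamide
Product: 38 hexa-TBS bis-MOM ether of the target, via aryllithium 37 (not isolated)
Conditions: n-BuLi, TMEDA, THF, −40 °C; then 15, −78 → 0 °C; NH4Cl (aq)
Reagents that add atoms: none
Why: Directed ortho-metalation at a ring-A position flanked by a MOM ether and the methoxy group (the two such positions are equivalent) and acylation by the Weinreb amide, whose chelated tetrahedral intermediate prevents over-addition, should give the (E)-chalcone.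

Step 19
Reactants: 38 hexa-TBS bis-MOM ether of the target
Product: 40 target, via bis-trimethylsilyl ether 39 (not isolated)
Conditions: Me3SiOTf, 2,2'-bipyridyl, MeCN, 0 °C → rt; then HF·pyridine, pyridine, THF, 0 °C → rt
Reagents that add atoms: none
Why: Silyl triflate/bipyridyl cleavage converts the aryl MOM acetals into labile trimethylsilyl ethers under non-acidic conditions and buffered fluoride then removes all silyl ethers, which should spare the chalcone, the benzylic pyran ether and both alkenes.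

Compound list

1 | methyl 3-(4-hydroxyphenyl)propanoate | COC(=O)CCc1ccc(O)cc1 | starting material
2 | methyl 3-[4-(TBSO)phenyl]propanoate | COC(=O)CCc1ccc(O[Si](C)(C)C(C)(C)C)cc1 | intermediate
3 | 3-[4-(TBSO)phenyl]propanal | O=CCCc1ccc(O[Si](C)(C)C(C)(C)C)cc1 | intermediate
4 | (3S)-1-[4-(TBSO)phenyl]hex-5-yn-3-ol | C#CC[C@@H](O)CCc1ccc(O[Si](C)(C)C(C)(C)C)cc1 | intermediate
5 | (3S)-3-(TBSO)-1-[4-(TBSO)phenyl]hex-5-yne | C#CC[C@@H](O[Si](C)(C)C(C)(C)C)CCc1ccc(O[Si](C)(C)C(C)(C)C)cc1 | intermediate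
6 | chlorobis(cyclopentadienyl)[(1E,4S)-4-(TBSO)-6-[4-(TBSO)phenyl]hex-1-en-1-yl]zirconium | Cl[Zr](C1C=CC=C1)(C1C=CC=C1)/C=C/C[C@@H](O[Si](C)(C)C(C)(C)C)CCc1ccc(O[Si](C)(C)C(C)(C)C)cc1 | intermediate (not isolated)
7 | (1E,4S)-1-iodo-4-(TBSO)-6-[4-(TBSO)phenyl]hex-1-ene | I/C=C/C[C@@H](O[Si](C)(C)C(C)(C)C)CCc1ccc(O[Si](C)(C)C(C)(C)C)cc1 | intermediate
8 | (E)-4-hydroxycinnamic acid | OC(=O)/C=C/c1ccc(O)cc1 | starting material
9 | TBS (E)-3-[4-(TBSO)phenyl]prop-2-enoate | CC(C)(C)[Si](C)(C)OC(=O)/C=C/c1ccc(O[Si](C)(C)C(C)(C)C)cc1 | intermediate (not isolated)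
10 | (E)-3-[4-(TBSO)phenyl]prop-2-enoic acid | OC(=O)/C=C/c1ccc(O[Si](C)(C)C(C)(C)C)cc1 | intermediate
11 | (S)-4-benzyl-oxazolidin-2-one | O=C1N[C@@H](Cc2ccccc2)CO1 | starting material
12 | mixed anhydride of 10 and pivalic acid | CC(C)(C)C(=O)OC(=O)/C=C/c1ccc(O[Si](C)(C)C(C)(C)C)cc1 | intermediate (not isolated)
13 | (4S)-4-benzyl-3-[(E)-3-[4-(TBSO)phenyl]prop-2-enoyl]oxazolidin-2-one | O=C(/C=C/c1ccc(O[Si](C)(C)C(C)(C)C)cc1)N1[C@@H](Cc2ccccc2)COC1=O | intermediate
14 | (E)-1-(1H-imidazol-1-yl)-3-[4-(TBSO)phenyl]prop-2-en-1-one (acyl imidazolide of 10) | O=C(/C=C/c1ccc(O[Si](C)(C)C(C)(C)C)cc1)n1ccnc1 | intermediate (not isolated)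
15 | (E)-N-methoxy-N-methyl-3-[4-(TBSO)phenyl]prop-2-enamide | CON(C)C(=O)/C=C/c1ccc(O[Si](C)(C)C(C)(C)C)cc1 | intermediate
16 | 5-methoxybenzene-1,3-diol | COc1cc(O)cc(O)c1 | starting material
17 | 1-methoxy-3,5-bis(methoxymethoxy)benzene | COCOc1cc(OC)cc(OCOC)c1 | intermediate
18 | 4-(4-hydroxyphenyl)butan-2-one (raspberry ketone) | CC(=O)CCc1ccc(O)cc1 | starting material
19 | 4-[4-(TBSO)phenyl]butan-2-one | CC(=O)CCc1ccc(O[Si](C)(C)C(C)(C)C)cc1 | intermediate
20 | [(1E,4S)-4-(TBSO)-6-[4-(TBSO)phenyl]hex-1-en-1-yl]lithium | [Li]/C=C/C[C@@H](O[Si](C)(C)C(C)(C)C)CCc1ccc(O[Si](C)(C)C(C)(C)C)cc1 | intermediate (not isolated)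
21 | [(1E,4S)-4-(TBSO)-6-[4-(TBSO)phenyl]hex-1-en-1-yl]magnesium bromide | Br[Mg]/C=C/C[C@@H](O[Si](C)(C)C(C)(C)C)CCc1ccc(O[Si](C)(C)C(C)(C)C)cc1 | intermediate (not isolated)
22 | (4S)-4-benzyl-3-{(3R,4E,7S)-7-(TBSO)-3,9-bis[4-(TBSO)phenyl]non-4-enoyl}oxazolidin-2-one | O=C(C[C@H](/C=C/C[C@@H](O[Si](C)(C)C(C)(C)C)CCc1ccc(O[Si](C)(C)C(C)(C)C)cc1)c1ccc(O[Si](C)(C)C(C)(C)C)cc1)N1[C@@H](Cc2ccccc2)COC1=O | intermediate
23 | 4-(TBSO)benzaldehyde | O=Cc1ccc(O[Si](C)(C)C(C)(C)C)cc1 | starting material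
24 | trimethylsilyl ether of 25 | C[Si](C)(C)O[C@H](c1ccc(O[Si](C)(C)C(C)(C)C)cc1)[C@H](C(=O)N1[C@@H](Cc2ccccc2)COC1=O)[C@H](/C=C/C[C@@H](O[Si](C)(C)C(C)(C)C)CCc1ccc(O[Si](C)(C)C(C)(C)C)cc1)c1ccc(O[Si](C)(C)C(C)(C)C)cc1 | intermediate (not isolated)
25 | (4S)-4-benzyl-3-{(2R,3S,4E,7S)-7-(TBSO)-2-[(S)-hydroxy[4-(TBSO)phenyl]methyl]-3,9-bis[4-(TBSO)phenyl]non-4-enoyl}oxazolidin-2-one (C-3 is spatially unchanged from 22; only its descriptor changes) | O[C@H](c1ccc(O[Si](C)(C)C(C)(C)C)cc1)[C@H](C(=O)N1[C@@H](Cc2ccccc2)COC1=O)[C@H](/C=C/C[C@@H](O[Si](C)(C)C(C)(C)C)CCc1ccc(O[Si](C)(C)C(C)(C)C)cc1)c1ccc(O[Si](C)(C)C(C)(C)C)cc1 | intermediate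
26 | (1S,2S)-1-[4-(TBSO)phenyl]-2-{(1S,2E,5S)-5-(TBSO)-1,7-bis[4-(TBSO)phenyl]hept-2-en-1-yl}propane-1,3-diol | O[C@H](c1ccc(O[Si](C)(C)C(C)(C)C)cc1)[C@H](CO)[C@H](/C=C/C[C@@H](O[Si](C)(C)C(C)(C)C)CCc1ccc(O[Si](C)(C)C(C)(C)C)cc1)c1ccc(O[Si](C)(C)C(C)(C)C)cc1 | intermediate
27 | (2R,3S,4E,7S)-7-(TBSO)-2-[(S)-hydroxy[4-(TBSO)phenyl]methyl]-3,9-bis[4-(TBSO)phenyl]non-4-enal | O[C@H](c1ccc(O[Si](C)(C)C(C)(C)C)cc1)[C@H](C=O)[C@H](/C=C/C[C@@H](O[Si](C)(C)C(C)(C)C)CCc1ccc(O[Si](C)(C)C(C)(C)C)cc1)c1ccc(O[Si](C)(C)C(C)(C)C)cc1 | intermediate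
28 | [4-methoxy-2,6-bis(methoxymethoxy)phenyl]lithium | COCOc1cc(OC)cc(OCOC)c1[Li] | intermediate (not isolated)
29 | (1S,2R)-3-[4-methoxy-2,6-bis(methoxymethoxy)phenyl]-1-[4-(TBSO)phenyl]-2-{(1S,2E,5S)-5-(TBSO)-1,7-bis[4-(TBSO)phenyl]hept-2-en-1-yl}propane-1,3-diol (C-3 epimers) | COc1cc(OCOC)c(C(O)[C@@H]([C@H](O)c2ccc(O[Si](C)(C)C(C)(C)C)cc2)[C@H](/C=C/C[C@@H](O[Si](C)(C)C(C)(C)C)CCc2ccc(O[Si](C)(C)C(C)(C)C)cc2)c2ccc(O[Si](C)(C)C(C)(C)C)cc2)c(OCOC)c1 | intermediate (not isolated)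
30 | (1S,2R)-3-methoxy-3-[4-methoxy-2,6-bis(methoxymethoxy)phenyl]-1-[4-(TBSO)phenyl]-2-{(1S,2E,5S)-5-(TBSO)-1,7-bis[4-(TBSO)phenyl]hept-2-en-1-yl}propan-1-ol (C-3 epimers) | COc1cc(OCOC)c(C(OC)[C@@H]([C@H](O)c2ccc(O[Si](C)(C)C(C)(C)C)cc2)[C@H](/C=C/C[C@@H](O[Si](C)(C)C(C)(C)C)CCc2ccc(O[Si](C)(C)C(C)(C)C)cc2)c2ccc(O[Si](C)(C)C(C)(C)C)cc2)c(OCOC)c1 | intermediate
31 | lithium 4-[4-(TBSO)phenyl]but-1-en-2-olate | [Li]OC(=C)CCc1ccc(O[Si](C)(C)C(C)(C)C)cc1 | intermediate (not isolated)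
32 | chloro(diisopropyl){4-[4-(TBSO)phenyl]but-1-en-2-yloxy}silane | C=C(CCc1ccc(O[Si](C)(C)C(C)(C)C)cc1)O[Si](Cl)(C(C)C)C(C)C | intermediate (not isolated)
33 | silaketal of 30: the O-1 hydroxyl carries a diisopropylsilyl group whose second oxygen is the enol ether of 19 (4-[4-(TBSO)phenyl]but-1-en-2-yloxy); carbinol carbon S and adjacent carbon spatially as in 30 | COc1cc(OCOC)c(C(OC)[C@@H]([C@H](O[Si](C(C)C)(C(C)C)OC(=C)CCc2ccc(O[Si](C)(C)C(C)(C)C)cc2)c2ccc(O[Si](C)(C)C(C)(C)C)cc2)[C@H](/C=C/C[C@@H](O[Si](C)(C)C(C)(C)C)CCc2ccc(O[Si](C)(C)C(C)(C)C)cc2)c2ccc(O[Si](C)(C)C(C)(C)C)cc2)c(OCOC)c1 | intermediate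
34 | C-alkylated ketone: the ring-A benzylic carbon (R; future C4) carries the 2-oxo-4-[4-(TBSO)phenyl]butyl chain, and O-1 carries Si(iPr)2OTf; other centres as in 33 | COc1cc(OCOC)c([C@H](CC(=O)CCc2ccc(O[Si](C)(C)C(C)(C)C)cc2)[C@@H]([C@H](O[Si](C(C)C)(C(C)C)OS(=O)(=O)C(F)(F)F)c2ccc(O[Si](C)(C)C(C)(C)C)cc2)[C@H](/C=C/C[C@@H](O[Si](C)(C)C(C)(C)C)CCc2ccc(O[Si](C)(C)C(C)(C)C)cc2)c2ccc(O[Si](C)(C)C(C)(C)C)cc2)c(OCOC)c1 | intermediate (not isolated)
35 | 3,4-dihydro-2H-pyranylium (O1=C6 oxocarbenium) triflate carrying the substituents of 36 at C2, C3, C4 and C6 | COc1cc(OCOC)c([C@@H]2CC(CCc3ccc(O[Si](C)(C)C(C)(C)C)cc3)=[O+][C@H](c3ccc(O[Si](C)(C)C(C)(C)C)cc3)[C@H]2[C@H](/C=C/C[C@@H](O[Si](C)(C)C(C)(C)C)CCc2ccc(O[Si](C)(C)C(C)(C)C)cc2)c2ccc(O[Si](C)(C)C(C)(C)C)cc2)c(OCOC)c1.[O-]S(=O)(=O)C(F)(F)F | intermediate (not isolated)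
36 | (2S,3R,4R,6S)-4-[4-methoxy-2,6-bis(methoxymethoxy)phenyl]-2-[4-(TBSO)phenyl]-6-{2-[4-(TBSO)phenyl]ethyl}-3-{(1S,2E,5S)-5-(TBSO)-1,7-bis[4-(TBSO)phenyl]hept-2-en-1-yl}tetrahydro-2H-pyran | COc1cc(OCOC)c([C@@H]2C[C@H](CCc3ccc(O[Si](C)(C)C(C)(C)C)cc3)O[C@H](c3ccc(O[Si](C)(C)C(C)(C)C)cc3)[C@H]2[C@H](/C=C/C[C@@H](O[Si](C)(C)C(C)(C)C)CCc2ccc(O[Si](C)(C)C(C)(C)C)cc2)c2ccc(O[Si](C)(C)C(C)(C)C)cc2)c(OCOC)c1 | intermediate
37 | aryllithium of 36, lithiated on ring A between a MOM ether and the methoxy group | COc1cc(OCOC)c([C@@H]2C[C@H](CCc3ccc(O[Si](C)(C)C(C)(C)C)cc3)O[C@H](c3ccc(O[Si](C)(C)C(C)(C)C)cc3)[C@H]2[C@H](/C=C/C[C@@H](O[Si](C)(C)C(C)(C)C)CCc2ccc(O[Si](C)(C)C(C)(C)C)cc2)c2ccc(O[Si](C)(C)C(C)(C)C)cc2)c(OCOC)c1[Li] | intermediate (not isolated)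
38 | target protected as hexa-TBS ether (five phenols and the secondary alcohol) and bis-MOM ether (ring A) | COc1cc(OCOC)c([C@@H]2C[C@H](CCc3ccc(O[Si](C)(C)C(C)(C)C)cc3)O[C@H](c3ccc(O[Si](C)(C)C(C)(C)C)cc3)[C@H]2[C@H](/C=C/C[C@@H](O[Si](C)(C)C(C)(C)C)CCc2ccc(O[Si](C)(C)C(C)(C)C)cc2)c2ccc(O[Si](C)(C)C(C)(C)C)cc2)c(OCOC)c1C(=O)/C=C/c1ccc(O[Si](C)(C)C(C)(C)C)cc1 | intermediate
39 | analogue of 38 with both ring-A MOM ethers replaced by trimethylsilyl ethers | COc1cc(O[Si](C)(C)C)c([C@@H]2C[C@H](CCc3ccc(O[Si](C)(C)C(C)(C)C)cc3)O[C@H](c3ccc(O[Si](C)(C)C(C)(C)C)cc3)[C@H]2[C@H](/C=C/C[C@@H](O[Si](C)(C)C(C)(C)C)CCc2ccc(O[Si](C)(C)C(C)(C)C)cc2)c2ccc(O[Si](C)(C)C(C)(C)C)cc2)c(O[Si](C)(C)C)c1C(=O)/C=C/c1ccc(O[Si](C)(C)C(C)(C)C)cc1 | intermediate (not isolated)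
40 | target | COc1cc(O)c([C@@H]2C[C@H](CCc3ccc(O)cc3)O[C@H](c3ccc(O)cc3)[C@H]2[C@H](/C=C/C[C@@H](O)CCc2ccc(O)cc2)c2ccc(O)cc2)c(O)c1C(=O)/C=C/c1ccc(O)cc1 | target

Total step count: 19. Longest linear sequence: 14 steps (steps 1–5 and 11–19).

Steps most likely to fail

Step 17 (Proposed new method). The tethered closure through an eight-membered transition state may be outrun by elimination of the benzylic cation or by intermolecular arylation, and the silyl-activated ketone might be reduced before O1 closes onto it. The fallback uses known chemistry and sets out from 30. Ketone 19 is converted (lithium diisopropylamide, Me3SiCl) into 2-(trimethylsilyloxy)-4-[4-(TBSO)phenyl]but-1-ene F1, which is used in excess in a BF3·OEt2-mediated SN1 benzylation of 30 at −78 °C. This forms the C4–C5 bond and, by spontaneous hemiketalisation, the O1–C6 bond of the δ-hydroxy ketone F2, whose C4 epimer would have to be removed by chromatography since the intermolecular attack lacks the tether control. The established Et3SiH/BF3·OEt2 reductive cyclisation of F2 then returns to the route at 36.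

Step 18. Deprotonation at benzylic or α-oxygenated C–H bonds, or attack of the alkyllithium on aryl silyl ethers, may compete with ring lithiation. The fallback sets out from 36: electrophilic bromination with N-bromosuccinimide (MeCN, −20 °C) at the only free, doubly activated position of ring A should give the aryl bromide F3. Bromine–lithium exchange (t-BuLi, THF, −78 °C) then generates 37 without a deprotonation step, and acylation with 15 returns to the route at 38.

Step 12. Soft enolisation of the hindered, β-branched imide may be sluggish and the anti/syn selectivity at the carbinol carbon may be poor, while the α-face selectivity imposed by the chelated enolate should hold. The fallback sets out from 22: the aldol mixture of 25 and its carbinol epimer F4 is oxidised with Dess–Martin periodinane to the single β-keto imide F5, whose α-centre is configurationally stable through A(1,3) strain. Reagent-controlled Corey–Bakshi–Shibata reduction of the aryl ketone (the enantiomer of 1-methyl-3,3-diphenyl-tetrahydro-pyrrolo[1,2-c][1,3,2]oxazaborole that favours 25 in a two-run screen, BH3·SMe2) should then deliver the (S)-carbinol and return to the route at 25.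

Further compounds

F1 | step 17 | 2-(trimethylsilyloxy)-4-[4-(TBSO)phenyl]but-1-ene | C=C(CCc1ccc(O[Si](C)(C)C(C)(C)C)cc1)O[Si](C)(C)C
F2 | step 17 | δ-hydroxy ketone: 34 with a free O-1 hydroxyl in place of the silyl triflate (open form of the cyclic hemiketal) | COc1cc(OCOC)c([C@H](CC(=O)CCc2ccc(O[Si](C)(C)C(C)(C)C)cc2)[C@@H]([C@H](O)c2ccc(O[Si](C)(C)C(C)(C)C)cc2)[C@H](/C=C/C[C@@H](O[Si](C)(C)C(C)(C)C)CCc2ccc(O[Si](C)(C)C(C)(C)C)cc2)c2ccc(O[Si](C)(C)C(C)(C)C)cc2)c(OCOC)c1
F3 | step 18 | ring-A monobromide of 36 (bromine between a MOM ether and the methoxy group) | COc1cc(OCOC)c([C@@H]2C[C@H](CCc3ccc(O[Si](C)(C)C(C)(C)C)cc3)O[C@H](c3ccc(O[Si](C)(C)C(C)(C)C)cc3)[C@H]2[C@H](/C=C/C[C@@H](O[Si](C)(C)C(C)(C)C)CCc2ccc(O[Si](C)(C)C(C)(C)C)cc2)c2ccc(O[Si](C)(C)C(C)(C)C)cc2)c(OCOC)c1Br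
F4 | step 12 | carbinol epimer of 25 ((R)-hydroxy(aryl)methyl) | O[C@@H](c1ccc(O[Si](C)(C)C(C)(C)C)cc1)[C@H](C(=O)N1[C@@H](Cc2ccccc2)COC1=O)[C@H](/C=C/C[C@@H](O[Si](C)(C)C(C)(C)C)CCc1ccc(O[Si](C)(C)C(C)(C)C)cc1)c1ccc(O[Si](C)(C)C(C)(C)C)cc1
F5 | step 12 | β-keto imide: 25 with the carbinol oxidised to the 4-(TBSO)benzoyl ketone | O=C(c1ccc(O[Si](C)(C)C(C)(C)C)cc1)[C@H](C(=O)N1[C@@H](Cc2ccccc2)COC1=O)[C@H](/C=C/C[C@@H](O[Si](C)(C)C(C)(C)C)CCc1ccc(O[Si](C)(C)C(C)(C)C)cc1)c1ccc(O[Si](C)(C)C(C)(C)C)cc1
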